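**Retrosynthetic overview**

1. The target is cut last at the central E-ethene bridge: the left aryl bromide, the right aryl bromide and a two-carbon vinylborate are joined in one flask. Suzuki–Miyaura vinylation of the right bromide comes first, then a Mizoroki–Heck coupling that forms the bond between C5 of the left benzofuran and the alkene CH. Both run on the free polyphenols. (Ring A is the benzo ring of the right half that carries the alkene; ring B is the dioxygenated benzo ring attached to C3 of ring A's heterocycle; "left" is the 7-hydroxy-dihydrobenzofuran.)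
2. Each 2,3-dihydrobenzofuran comes from a diaryldiazomethane with an ortho 4-methoxybenzyl ether. An enantioselective rhodium-carbene 1,5-C–H insertion closes the O1–C2–C3 ring by making the C2–C3 bond and sets C3. BBr3 then frees the phenols and epimerises C2 to trans.
3. Order of ring formation: the left heterocycle (step 5); in the right half the heterocycle on ring B first (step 13), then the heterocycle on ring A (step 15), after ring A has been attached as a nitrile to the aryl Grignard reagent of the first ring.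
4. Enabling feature: the bridge sits on C5 of the left benzofuran (para to O1, hydrogen on C4 and C6, hydroxyl only at the meta carbon C7) and on C6 of ring A's benzofuran (hydrogen on C5 and C7). Both carbons are unhindered, have no ortho hydroxyl and lie far from all six stereocentres, so both can be carried as bromides from commercial bromoarenes and bridged last.

Key step: step 17

Assumption (chemistry): Rh2(S-PTAD)4, dirhodium tetrakis[(S)-(1-adamantyl)(phthalimido)acetate], is taken to give the 3S carbene-carbon configuration (steps 5 and 13) and Rh2(R-PTAD)4 the 3R configuration (step 15); if the sense of induction is the reverse, the two catalyst enantiomers are exchanged.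

**Route**

Step 1
Reactants: 1 5-bromo-2-hydroxy-3-methoxybenzaldehyde; 2 4-methoxybenzyl chloride
Product: 3 5-bromo-3-methoxy-2-[(4-methoxybenzyl)oxy]benzaldehyde
Conditions: K2CO3, n-Bu4NI (cat.), DMF, 60 °C
Reagents that add atoms: none
Why: Williamson O-alkylation of the phenoxide (SN2 on the benzylic chloride) installs the 4-methoxybenzyl ether whose O–CH2 group becomes C2 of the left dihydrobenzofuran.

Step 2
Reactants: 3 5-bromo-3-methoxy-2-[(4-methoxybenzyl)oxy]benzaldehyde; 4 (3,5-dimethoxyphenyl)magnesium chloride (THF solution)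
Product: 5 [5-bromo-3-methoxy-2-[(4-methoxybenzyl)oxy]phenyl](3,5-dimethoxyphenyl)methanol (racemic)
Conditions: THF, −40 → 0 °C; aq NH4Cl
Reagents that add atoms: none
Why: Grignard 1,2-addition to the aldehyde at low temperature leaves the aryl bromide untouched, and the carbinol centre is left racemic because the next step removes it.

Step 3
Reactants: 5 [5-bromo-3-methoxy-2-[(4-methoxybenzyl)oxy]phenyl](3,5-dimethoxyphenyl)methanol
Product: 6 [5-bromo-3-methoxy-2-[(4-methoxybenzyl)oxy]phenyl](3,5-dimethoxyphenyl)methanone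
Conditions: activated MnO2, CH2Cl2, rt
Reagents that add atoms: none
Why: Oxidation of a doubly benzylic secondary alcohol to the diaryl ketone with MnO2 is mild enough for the benzyl ether and the aryl bromide.

Step 4
Reactants: 6 [5-bromo-3-methoxy-2-[(4-methoxybenzyl)oxy]phenyl](3,5-dimethoxyphenyl)methanone
Product: 7 hydrazone of ketone 6 (E/Z mixture)
Conditions: N2H4·H2O (10 equiv), AcOH (cat.), EtOH, 80 °C
Reagents that add atoms: hydrazine monohydrate, NN.O
Why: Hydrazone formation by acid-catalysed condensation, the excess of hydrazine suppressing azine formation.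

Step 5
Reactants: 7 hydrazone of ketone 6
Product: 9 (2R,3S)-5-bromo-3-(3,5-dimethoxyphenyl)-7-methoxy-2-(4-methoxyphenyl)-2,3-dihydro-1-benzofuran (2,3-cis), via diaryldiazomethane 8 (not isolated)
Conditions: MnO2, CH2Cl2, 0 °C → rt; filter; Rh2(S-PTAD)4 (1 mol %), CH2Cl2, 0 °C
Reagents that add atoms: none
Why: MnO2 dehydrogenates the hydrazone to the diaryldiazomethane, and the chiral divalent rhodium carboxylate turns it into a donor/donor carbene that inserts into the ether-activated benzylic C–H bond (enantioselective intramolecular 1,5-C–H insertion); the catalyst sets C3 as S and the insertion transition state places the two aryl groups cis (2R).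

Step 6
Reactants: 9 (2R,3S)-5-bromo-3-(3,5-dimethoxyphenyl)-7-methoxy-2-(4-methoxyphenyl)-2,3-dihydro-1-benzofuran
Product: 10 5-[(2S,3S)-5-bromo-7-hydroxy-2-(4-hydroxyphenyl)-2,3-dihydro-1-benzofuran-3-yl]benzene-1,3-diol (2,3-trans)
Conditions: BBr3 (excess), CH2Cl2, −78 °C → rt; H2O, 0 °C
Reagents that add atoms: none
Why: BBr3 cleaves the four aryl methyl ethers (Lewis-acid ether cleavage) and, by reversible ionisation of the benzylic C2–O1 bond to a 4-oxybenzyl cation that recloses, should epimerise C2 to the more stable 2,3-trans isomer (2S), while C3 (S) and the C–Br bond are untouched.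

Step 7
Reactants: 11 4-bromo-2-hydroxybenzonitrile; 2 4-methoxybenzyl chloride
Product: 12 4-bromo-2-[(4-methoxybenzyl)oxy]benzonitrile
Conditions: K2CO3, n-Bu4NI (cat.), DMF, 60 °C
Reagents that add atoms: none
Why: Williamson O-alkylation as in step 1 gives the ring-A building block whose nitrile carbon becomes C3 and whose O–CH2 group becomes C2 of ring A's heterocycle.

Step 8
Reactants: 13 1-bromo-3,5-dimethoxybenzene
Product: 14 2-bromo-4,6-dimethoxybenzaldehyde
Conditions: POCl3, DMF, 0 → 90 °C; H2O
Reagents that add atoms: N,N-dimethylformamide, CN(C)C=O; water, O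
Why: Vilsmeier–Haack formylation of the electron-rich arene should occur at C2, para to one methoxy group and ortho to the other, in preference to the more crowded position between the two methoxy groups.

Step 9
Reactants: 14 2-bromo-4,6-dimethoxybenzaldehyde
Product: 15 2-bromo-6-hydroxy-4-methoxybenzaldehyde
Conditions: BCl3 (1.1 equiv), CH2Cl2, −78 → 0 °C; H2O
Reagents that add atoms: none
Why: BCl3 chelated between the aldehyde oxygen and the ortho methoxy group cleaves only that methyl ether (chelation-controlled ortho-demethylation), which tells the two ring oxygens apart.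

Step 10
Reactants: 15 2-bromo-6-hydroxy-4-methoxybenzaldehyde
Product: 17 2-bromo-6-hydroxy-4-methoxybenzonitrile, via aldoxime 16 (not isolated)
Conditions: NH2OH·HCl, HCO2Na, HCO2H, 100 °C
Reagents that add atoms: hydroxylamine hydrochloride, NO.Cl
Why: One-pot aldehyde-to-nitrile conversion by oxime formation and formic-acid-promoted dehydration gives the nitrile that will accept the aryl nucleophile.

Step 11
Reactants: 17 2-bromo-6-hydroxy-4-methoxybenzonitrile; 2 4-methoxybenzyl chloride
Product: 18 2-bromo-4-methoxy-6-[(4-methoxybenzyl)oxy]benzonitrile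
Conditions: K2CO3, n-Bu4NI (cat.), DMF, 60 °C
Reagents that add atoms: none
Why: Williamson O-alkylation as in step 1.

Step 12
Reactants: 18 2-bromo-4-methoxy-6-[(4-methoxybenzyl)oxy]benzonitrile; 4 (3,5-dimethoxyphenyl)magnesium chloride
Product: 21 hydrazone of [2-bromo-4-methoxy-6-[(4-methoxybenzyl)oxy]phenyl](3,5-dimethoxyphenyl)methanone (E/Z mixture), via N-chloromagnesio ketimine 19 (not isolated), via N–H ketimine 20 (not isolated)
Conditions: THF–toluene, 25 → 60 °C; MeOH, 0 °C; N2H4·H2O (10 equiv), AcOH (cat.), EtOH, 70 °C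
Reagents that add atoms: hydrazine monohydrate, NN.O
Why: Grignard addition to the nitrile stops at the N-magnesio ketimine, methanol frees the N–H ketimine, and hydrazine exchanges with it (transimination), so the hydrazone is reached without the doubly ortho-substituted ketone, which would condense poorly.

Step 13
Reactants: 21 hydrazone from step 12
Product: 23 (2R,3S)-4-bromo-3-(3,5-dimethoxyphenyl)-6-methoxy-2-(4-methoxyphenyl)-2,3-dihydro-1-benzofuran (2,3-cis), via diaryldiazomethane 22 (not isolated)
Conditions: MnO2, CH2Cl2, 0 °C → rt; filter; Rh2(S-PTAD)4 (1 mol %), CH2Cl2, 0 °C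
Reagents that add atoms: none
Why: Same hydrazone dehydrogenation and enantioselective rhodium-carbene 1,5-C–H insertion as in step 5; the catalyst sets C3 as S, the insertion gives the 2,3-cis ring (2R), and the ortho bromine is a spectator.

Step 14
Reactants: 23 (2R,3S)-4-bromo-3-(3,5-dimethoxyphenyl)-6-methoxy-2-(4-methoxyphenyl)-2,3-dihydro-1-benzofuran; 12 4-bromo-2-[(4-methoxybenzyl)oxy]benzonitrile
Product: 27 hydrazone of the diaryl ketone that links C4 of benzofuran 23 to C1 of the 4-bromo-2-[(4-methoxybenzyl)oxy]phenyl ring (E/Z mixture), via arylmagnesium bromide 24 (not isolated), via N-bromomagnesio ketimine 25 (not isolated), via N–H ketimine 26 (not isolated)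
Conditions: Mg turnings, LiCl, THF, 25 °C; then 12, THF, 0 → 50 °C; MeOH, 0 °C; N2H4·H2O (10 equiv), AcOH (cat.), EtOH, 70 °C
Reagents that add atoms: hydrazine monohydrate, NN.O
Why: LiCl-assisted magnesium insertion into the aryl bromide and addition of the aryl Grignard reagent to the nitrile of 12, whose own C–Br bond does not exchange with an arylmagnesium halide, give the ketimine, which is converted into the hydrazone by transimination as in step 12; no stereocentre is touched.

Step 15
Reactants: 27 hydrazone from step 14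
Product: 29 (2S,3R)-6-bromo-3-[(2R,3S)-3-(3,5-dimethoxyphenyl)-6-methoxy-2-(4-methoxyphenyl)-2,3-dihydro-1-benzofuran-4-yl]-2-(4-methoxyphenyl)-2,3-dihydro-1-benzofuran (both rings cis), via diaryldiazomethane 28 (not isolated)
Conditions: MnO2, CH2Cl2, 0 °C → rt; filter; Rh2(R-PTAD)4 (1 mol %), CH2Cl2, 0 °C
Reagents that add atoms: none
Why: Same dehydrogenation and rhodium-carbene 1,5-C–H insertion as in step 5, now with the enantiomeric catalyst to set C3 of ring A's heterocycle as R (2,3-cis, 2S); the resident ring sits on the aryl group that can rotate about its bond to the carbene carbon, so the catalyst rather than the substrate should choose the face, and the benzylic ether CH2 is the only C–H bond within reach of a five-membered transition state.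

Step 16
Reactants: 29 cis,cis pentamethyl ether bromide from step 15
Product: 30 (2R,3R)-6-bromo-3-[(2S,3S)-3-(3,5-dihydroxyphenyl)-6-hydroxy-2-(4-hydroxyphenyl)-2,3-dihydro-1-benzofuran-4-yl]-2-(4-hydroxyphenyl)-2,3-dihydro-1-benzofuran (both rings trans)
Conditions: BBr3 (excess), CH2Cl2, −78 °C → rt; H2O, 0 °C
Reagents that add atoms: none
Why: BBr3 cleaves the five aryl methyl ethers and, as in step 6, should equilibrate both benzylic C2 centres through ring-opened 4-oxybenzyl cations to the all-trans compound, the two C3 centres being configurationally stable.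

Step 17
Reactants: 30 right pentahydroxy bromide from step 16; 31 potassium vinyltrifluoroborate; 10 left tetrahydroxy bromide from step 6
Product: 33 target CNP0265934.1, via pentahydroxy styrene 32 (not isolated)
Conditions: 31 (1.05 equiv), PdCl2(dppf) (5 mol %), Et3N, n-PrOH–H2O, 80 °C; concentrate; then 10 (1.0 equiv), Pd(OAc)2 (5 mol %), P(o-tol)3 (12 mol %), Et3N, DMF, 100 °C, argon
Reagents that add atoms: none
Why: In the first stage zerovalent palladium inserts into the C6–Br bond of 30, and transmetalation with the vinylborate followed by reductive elimination gives styrene 32 (Suzuki–Miyaura vinylation); in the second stage oxidative addition to the C5–Br bond of 10, syn-carbopalladation of the terminal alkene carbon of 32 and syn-β-hydride elimination form the bond between C5 of the left benzofuran and the alkene CH (Mizoroki–Heck reaction). The closest known reaction types are one-pot vinylation/Heck syntheses of unsymmetrical stilbenes and Heck couplings of unprotected bromophenols. No ring is closed and no stereocentre is created; the only new stereo-element is the E double bond, which follows from β-hydride elimination through the rotamer with the two aryl groups anti. The step needs the two bromides to react one after the other and the aryl group to go to the terminal alkene carbon: the first is secured by consuming 30 with one equivalent of 31 before 10 is added, the second by the steric preference of the neutral arylpalladium bromide pathway. The nine free hydroxyls should be tolerated because neither C–Br carbon has an ortho hydroxyl and triethylamine is too weak a base to form the phenoxides that could open the 2-(4-hydroxyphenyl)dihydrobenzofurans through para-quinone methides, and all six stereocentres lie at least three bonds from the reacting carbons. In one flask the step therefore builds both aryl–alkene bonds of the central stilbene and delivers the target itself, with no protecting-group step after it.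

**Compound list**

1 | 5-bromo-2-hydroxy-3-methoxybenzaldehyde | O=Cc1cc(Br)cc(OC)c1O | starting material
2 | 4-methoxybenzyl chloride | COc1ccc(CCl)cc1 | starting material
3 | 5-bromo-3-methoxy-2-[(4-methoxybenzyl)oxy]benzaldehyde | O=Cc1cc(Br)cc(OC)c1OCc1ccc(OC)cc1 | intermediate
4 | (3,5-dimethoxyphenyl)magnesium chloride | COc1cc([Mg]Cl)cc(OC)c1 | starting material
5 | [5-bromo-3-methoxy-2-[(4-methoxybenzyl)oxy]phenyl](3,5-dimethoxyphenyl)methanol, racemic | OC(c1cc(OC)cc(OC)c1)c1cc(Br)cc(OC)c1OCc1ccc(OC)cc1 | intermediate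
6 | [5-bromo-3-methoxy-2-[(4-methoxybenzyl)oxy]phenyl](3,5-dimethoxyphenyl)methanone | O=C(c1cc(OC)cc(OC)c1)c1cc(Br)cc(OC)c1OCc1ccc(OC)cc1 | intermediate
7 | hydrazone of 6 | NN=C(c1cc(OC)cc(OC)c1)c1cc(Br)cc(OC)c1OCc1ccc(OC)cc1 | intermediate
8 | 5-bromo-1-[diazo(3,5-dimethoxyphenyl)methyl]-3-methoxy-2-[(4-methoxybenzyl)oxy]benzene | [N-]=[N+]=C(c1cc(OC)cc(OC)c1)c1cc(Br)cc(OC)c1OCc1ccc(OC)cc1 | intermediate (not isolated)
9 | (2R,3S)-5-bromo-3-(3,5-dimethoxyphenyl)-7-methoxy-2-(4-methoxyphenyl)-2,3-dihydro-1-benzofuran | COc1ccc([C@@H]2Oc3c(OC)cc(Br)cc3[C@@H]2c2cc(OC)cc(OC)c2)cc1 | intermediate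
10 | 5-[(2S,3S)-5-bromo-7-hydroxy-2-(4-hydroxyphenyl)-2,3-dihydro-1-benzofuran-3-yl]benzene-1,3-diol | Oc1ccc([C@H]2Oc3c(O)cc(Br)cc3[C@@H]2c2cc(O)cc(O)c2)cc1 | intermediate
11 | 4-bromo-2-hydroxybenzonitrile | N#Cc1ccc(Br)cc1O | starting material
12 | 4-bromo-2-[(4-methoxybenzyl)oxy]benzonitrile | N#Cc1ccc(Br)cc1OCc1ccc(OC)cc1 | intermediate
13 | 1-bromo-3,5-dimethoxybenzene | COc1cc(Br)cc(OC)c1 | starting material
14 | 2-bromo-4,6-dimethoxybenzaldehyde | O=Cc1c(Br)cc(OC)cc1OC | intermediate
15 | 2-bromo-6-hydroxy-4-methoxybenzaldehyde | O=Cc1c(Br)cc(OC)cc1O | intermediate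
16 | 2-bromo-6-hydroxy-4-methoxybenzaldehyde oxime | ON=Cc1c(Br)cc(OC)cc1O | intermediate (not isolated)
17 | 2-bromo-6-hydroxy-4-methoxybenzonitrile | N#Cc1c(Br)cc(OC)cc1O | intermediate
18 | 2-bromo-4-methoxy-6-[(4-methoxybenzyl)oxy]benzonitrile | N#Cc1c(Br)cc(OC)cc1OCc1ccc(OC)cc1 | intermediate
19 | N-chloromagnesio ketimine from 18 and 4 | Cl[Mg]N=C(c1cc(OC)cc(OC)c1)c1c(Br)cc(OC)cc1OCc1ccc(OC)cc1 | intermediate (not isolated)
20 | 1-[2-bromo-4-methoxy-6-[(4-methoxybenzyl)oxy]phenyl]-1-(3,5-dimethoxyphenyl)methanimine | N=C(c1cc(OC)cc(OC)c1)c1c(Br)cc(OC)cc1OCc1ccc(OC)cc1 | intermediate (not isolated)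
21 | hydrazone of [2-bromo-4-methoxy-6-[(4-methoxybenzyl)oxy]phenyl](3,5-dimethoxyphenyl)methanone | NN=C(c1cc(OC)cc(OC)c1)c1c(Br)cc(OC)cc1OCc1ccc(OC)cc1 | intermediate
22 | 1-bromo-2-[diazo(3,5-dimethoxyphenyl)methyl]-5-methoxy-3-[(4-methoxybenzyl)oxy]benzene | [N-]=[N+]=C(c1cc(OC)cc(OC)c1)c1c(Br)cc(OC)cc1OCc1ccc(OC)cc1 | intermediate (not isolated)
23 | (2R,3S)-4-bromo-3-(3,5-dimethoxyphenyl)-6-methoxy-2-(4-methoxyphenyl)-2,3-dihydro-1-benzofuran | Brc1cc(OC)cc2c1[C@H](c1cc(OC)cc(OC)c1)[C@H](c1ccc(OC)cc1)O2 | intermediate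
24 | arylmagnesium bromide of 23 (magnesium at C4, configuration unchanged) | Br[Mg]c1cc(OC)cc2c1[C@H](c1cc(OC)cc(OC)c1)[C@H](c1ccc(OC)cc1)O2 | intermediate (not isolated)
25 | N-bromomagnesio ketimine from 24 and 12 | Br[Mg]N=C(c1ccc(Br)cc1OCc1ccc(OC)cc1)c1cc(OC)cc2c1[C@H](c1cc(OC)cc(OC)c1)[C@H](c1ccc(OC)cc1)O2 | intermediate (not isolated)
26 | N–H ketimine linking C4 of benzofuran 23 to the 4-bromo-2-[(4-methoxybenzyl)oxy]phenyl ring | N=C(c1ccc(Br)cc1OCc1ccc(OC)cc1)c1cc(OC)cc2c1[C@H](c1cc(OC)cc(OC)c1)[C@H](c1ccc(OC)cc1)O2 | intermediate (not isolated)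
27 | hydrazone corresponding to ketimine 26 | NN=C(c1ccc(Br)cc1OCc1ccc(OC)cc1)c1cc(OC)cc2c1[C@H](c1cc(OC)cc(OC)c1)[C@H](c1ccc(OC)cc1)O2 | intermediate
28 | diaryldiazomethane corresponding to hydrazone 27 | [N-]=[N+]=C(c1ccc(Br)cc1OCc1ccc(OC)cc1)c1cc(OC)cc2c1[C@H](c1cc(OC)cc(OC)c1)[C@H](c1ccc(OC)cc1)O2 | intermediate (not isolated)
29 | (2S,3R)-6-bromo-3-[(2R,3S)-3-(3,5-dimethoxyphenyl)-6-methoxy-2-(4-methoxyphenyl)-2,3-dihydro-1-benzofuran-4-yl]-2-(4-methoxyphenyl)-2,3-dihydro-1-benzofuran | Brc1ccc2c(c1)O[C@H](c1ccc(OC)cc1)[C@@H]2c1cc(OC)cc2c1[C@H](c1cc(OC)cc(OC)c1)[C@H](c1ccc(OC)cc1)O2 | intermediate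
30 | (2R,3R)-6-bromo-3-[(2S,3S)-3-(3,5-dihydroxyphenyl)-6-hydroxy-2-(4-hydroxyphenyl)-2,3-dihydro-1-benzofuran-4-yl]-2-(4-hydroxyphenyl)-2,3-dihydro-1-benzofuran | Brc1ccc2c(c1)O[C@@H](c1ccc(O)cc1)[C@@H]2c1cc(O)cc2c1[C@H](c1cc(O)cc(O)c1)[C@@H](c1ccc(O)cc1)O2 | intermediate
31 | potassium vinyltrifluoroborate | C=C[B-](F)(F)F.[K+] | starting material
32 | 6-ethenyl analogue of 30 (same configuration, all nine... five hydroxyls free) | C=Cc1ccc2c(c1)O[C@@H](c1ccc(O)cc1)[C@@H]2c1cc(O)cc2c1[C@H](c1cc(O)cc(O)c1)[C@@H](c1ccc(O)cc1)O2 | intermediate (not isolated)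
33 | CNP0265934.1: 5-[(2S,3S)-5-[(E)-2-[(2R,3R)-3-[(2S,3S)-3-(3,5-dihydroxyphenyl)-6-hydroxy-2-(4-hydroxyphenyl)-2,3-dihydro-1-benzofuran-4-yl]-2-(4-hydroxyphenyl)-2,3-dihydro-1-benzofuran-6-yl]ethenyl]-7-hydroxy-2-(4-hydroxyphenyl)-2,3-dihydro-1-benzofuran-3-yl]benzene-1,3-diol | Oc1ccc([C@H]2Oc3c(O)cc(/C=C/c4ccc5c(c4)O[C@@H](c4ccc(O)cc4)[C@@H]5c4cc(O)cc5c4[C@H](c4cc(O)cc(O)c4)[C@@H](c4ccc(O)cc4)O5)cc3[C@@H]2c2cc(O)cc(O)c2)cc1 | target

**Step count and risks**

Total step count: 17. Longest linear sequence: 10 steps (steps 8 to 17).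

Steps most likely to fail:

1. Step 17. The palladium catalyst may be deactivated and the electron-rich free polyphenols may degrade oxidatively under hot basic conditions; the 2-(4-hydroxyphenyl)dihydrobenzofuran rings may open through para-quinone methides; incomplete vinylation would lead to symmetrical coupling. The fallback sets out from 10 and 30 and returns at 33. Both bromides are peracetylated (Ac2O, pyridine, 25 °C) to the left tetraacetate F1 and the right pentaacetate F2. F2 is vinylated under base-free Stille conditions (tributyl(vinyl)stannane, Pd(PPh3)4, toluene, 100 °C) to the pentaacetate styrene F3, which is isolated. F3 is coupled with F1 in a Mizoroki–Heck reaction (Pd(OAc)2, P(o-tol)3, Et3N, DMF, 100 °C) to the nonaacetate of the target F4. Transesterification with a catalytic amount of K2CO3 in methanol at 0 °C then gives 33.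

2. Step 16. The strong Lewis acid may over-react at the two benzylic ether carbons (bromide capture or Friedel–Crafts alkylation of the neighbouring dioxygenated rings by the ring-opened cations), or epimerisation may stay incomplete and leave a mixture of C2 epimers. The fallback sets out from 29 and returns at 30. The two events are separated: trifluoroacetic acid in CH2Cl2 at 25 °C first epimerises both C2 centres to give the all-trans pentamethyl ether F5, and the methyl ethers are then cleaved under milder iodide-assisted conditions (BCl3, n-Bu4NI, CH2Cl2, −78 → 0 °C) to give 30.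

3. Step 12. The Grignard reagent may attack the ring instead of the doubly ortho-substituted nitrile (displacement of the ortho benzyloxy group or bromine–magnesium exchange), or hydrazine may exchange too slowly at the crowded imine carbon. The fallback sets out from 15 and returns at 21, using the carbonyl route of the left half. Aldehyde 15 is O-alkylated with 2 (K2CO3, DMF, 60 °C) to the benzyl-protected aldehyde F6. Reagent 4 is added at −40 °C to give the carbinol F7, which MnO2 oxidises to the ketone F8. Forced condensation with anhydrous hydrazine (n-BuOH, 120 °C, sealed tube) then gives 21.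

Further compounds

F1 | step 17 | tetraacetate of 10, (2S,3S) | CC(=O)Oc1ccc([C@H]2Oc3c(OC(C)=O)cc(Br)cc3[C@@H]2c2cc(OC(C)=O)cc(OC(C)=O)c2)cc1
F2 | step 17 | pentaacetate of 30 | Brc1ccc2c(c1)O[C@@H](c1ccc(OC(C)=O)cc1)[C@@H]2c1cc(OC(C)=O)cc2c1[C@H](c1cc(OC(C)=O)cc(OC(C)=O)c1)[C@@H](c1ccc(OC(C)=O)cc1)O2
F3 | step 17 | pentaacetate of styrene 32 | C=Cc1ccc2c(c1)O[C@@H](c1ccc(OC(C)=O)cc1)[C@@H]2c1cc(OC(C)=O)cc2c1[C@H](c1cc(OC(C)=O)cc(OC(C)=O)c1)[C@@H](c1ccc(OC(C)=O)cc1)O2
F4 | step 17 | nonaacetate of target 33 | CC(=O)Oc1ccc([C@H]2Oc3c(OC(C)=O)cc(/C=C/c4ccc5c(c4)O[C@@H](c4ccc(OC(C)=O)cc4)[C@@H]5c4cc(OC(C)=O)cc5c4[C@H](c4cc(OC(C)=O)cc(OC(C)=O)c4)[C@@H](c4ccc(OC(C)=O)cc4)O5)cc3[C@@H]2c2cc(OC(C)=O)cc(OC(C)=O)c2)cc1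
F5 | step 16 | (2R,3R)-6-bromo-3-[(2S,3S)-3-(3,5-dimethoxyphenyl)-6-methoxy-2-(4-methoxyphenyl)-2,3-dihydro-1-benzofuran-4-yl]-2-(4-methoxyphenyl)-2,3-dihydro-1-benzofuran | Brc1ccc2c(c1)O[C@@H](c1ccc(OC)cc1)[C@@H]2c1cc(OC)cc2c1[C@H](c1cc(OC)cc(OC)c1)[C@@H](c1ccc(OC)cc1)O2
F6 | step 12 | 2-bromo-4-methoxy-6-[(4-methoxybenzyl)oxy]benzaldehyde | O=Cc1c(Br)cc(OC)cc1OCc1ccc(OC)cc1
F7 | step 12 | [2-bromo-4-methoxy-6-[(4-methoxybenzyl)oxy]phenyl](3,5-dimethoxyphenyl)methanol, racemic | OC(c1cc(OC)cc(OC)c1)c1c(Br)cc(OC)cc1OCc1ccc(OC)cc1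
F8 | step 12 | [2-bromo-4-methoxy-6-[(4-methoxybenzyl)oxy]phenyl](3,5-dimethoxyphenyl)methanone | O=C(c1cc(OC)cc(OC)c1)c1c(Br)cc(OC)cc1OCc1ccc(OC)cc1
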